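**Plan**

- Retrosynthesis: free the two phenols last; re-oxidise the benzylic CH2 (C7') on C4 to a ketone; cut the exocyclic C3–C9 bond to give an aroyl-2,5-dihydrofuran and iodomethyl stearate. The dihydrofuran is cut at C7'–C(=O) (Weinreb ketone synthesis), at C3=C4 (ring-closing metathesis) and at O1–C5 (etherification), back to an (S)-aryl vinyl carbinol from vanillin.
- Enabling feature: in the oxolane, C3 lies β to C7' through ring carbon C4. A C7' ketone plus a C3=C4 double bond therefore makes C3 the β-carbon of an enone inside the ring, next to the C2–aryl stereocentre.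
- Forward order: vanillin → (S)-carbinol → ether → the single ring closed by metathesis → aroyl group added → the C19 stearoyloxymethyl chain joined at C3 by radical conjugate addition → C7'=O taken down to CH2 → phenols freed.
- Stereochemistry: C2 comes from a lipase resolution. C3 (anti to the C2 aryl) and C4 (hydrogen delivered anti to the new C3 arm, giving the kinetic 3,4-cis arrangement) should both arise in the key step by relay from C2.

Key step: step 11

Remark: the SMILES is read as the (2S,3R,4R) isomer (C2 aryl trans to the C3 arm, C3 arm cis to the C4 benzyl). Locants: oxolane O1, C2 (aryl), C3, C4, C5; C9 is the CH2O carbon on C3; C7' is the benzylic carbon on C4.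

**Route**

Step 1
Reactants: 1 vanillin; 2 triisopropylsilyl chloride
Product: 3 3-methoxy-4-(triisopropylsilyloxy)benzaldehyde
Conditions: imidazole, DMF, rt
Reagents that add atoms: triisopropylsilyl chloride (2), CC(C)[Si](Cl)(C(C)C)C(C)C
Why: Imidazole-promoted silylation of a phenol should give a bulky aryl silyl ether that tolerates the Grignard, hydride, organolithium, radical and acidic steps and is later removed by fluoride without touching the ester.

Step 2
Reactants: 3 3-methoxy-4-(triisopropylsilyloxy)benzaldehyde; 4 vinylmagnesium bromide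
Product: 5 rac-1-[3-methoxy-4-(triisopropylsilyloxy)phenyl]prop-2-en-1-ol
Conditions: THF, −78 → 0 °C; then H2O
Reagents that add atoms: vinylmagnesium bromide (4), C=C[Mg]Br
Why: Grignard 1,2-addition to an aryl aldehyde should give the racemic aryl vinyl carbinol, the substrate for the resolution.

Step 3
Reactants: 5 rac-1-[3-methoxy-4-(triisopropylsilyloxy)phenyl]prop-2-en-1-ol; 6 vinyl acetate
Product: 7 (1S)-1-[3-methoxy-4-(triisopropylsilyloxy)phenyl]prop-2-en-1-ol
Conditions: Novozym 435 (immobilised Candida antarctica lipase B), MTBE, 30 °C, run to just beyond half conversion; chromatography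
Reagents that add atoms: none
Why: In this lipase kinetic resolution (irreversible transesterification) the enzyme should acylate the (R)-enantiomer, with aryl as the large and vinyl as the medium group (Kazlauskas rule), so the unreacted alcohol is the (S)-enantiomer that becomes C2 of the target.

Step 4
Reactants: 7 (1S)-1-[3-methoxy-4-(triisopropylsilyloxy)phenyl]prop-2-en-1-ol; 8 ethyl 2-(bromomethyl)prop-2-enoate
Product: 9 ethyl 2-({[(1S)-1-[3-methoxy-4-(triisopropylsilyloxy)phenyl]prop-2-en-1-yl]oxy}methyl)prop-2-enoate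
Conditions: NaH, THF, 0 °C → rt
Reagents that add atoms: ethyl 2-(bromomethyl)prop-2-enoate (8), C=C(CBr)C(=O)OCC
Why: Williamson etherification of the alkoxide with the activated allylic bromide (SN2 and SN2' give the same product) forms the O1–C5 bond without touching the C–O bond at the stereocentre.

Step 5
Reactants: 9 ethyl 2-({[(1S)-1-[3-methoxy-4-(triisopropylsilyloxy)phenyl]prop-2-en-1-yl]oxy}methyl)prop-2-enoate
Product: 10 ethyl (5S)-5-[3-methoxy-4-(triisopropylsilyloxy)phenyl]-2,5-dihydrofuran-3-carboxylate
Conditions: second-generation Grubbs catalyst (5 mol %), 1,4-benzoquinone (10 mol %), CH2Cl2, 40 °C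
Reagents that add atoms: none
Why: Ring-closing metathesis of an allyl ether onto a 2-substituted acrylate is an established entry to 2,5-dihydrofuran-3-carboxylates; the ruthenium carbene should load at the vinyl group and close the five-membered ring with loss of ethene, and benzoquinone suppresses double-bond migration.

Step 6
Reactants: 10 ethyl (5S)-5-[3-methoxy-4-(triisopropylsilyloxy)phenyl]-2,5-dihydrofuran-3-carboxylate; 11 N,O-dimethylhydroxylamine hydrochloride
Product: 12 (5S)-N-methoxy-5-[3-methoxy-4-(triisopropylsilyloxy)phenyl]-N-methyl-2,5-dihydrofuran-3-carboxamide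
Conditions: AlMe3, CH2Cl2, 0 °C → rt; then aqueous Rochelle salt
Reagents that add atoms: N,O-dimethylhydroxylamine hydrochloride (11), CNOC.Cl
Why: Aluminium-amide aminolysis of the ester (Weinreb amide formation) is Lewis-acidic and not basic, so the acidic C5–H of the dihydrofuran should not be deprotonated.

Step 7
Reactants: 13 4-bromo-2-methoxyphenol; 2 triisopropylsilyl chloride
Product: 14 (4-bromo-2-methoxyphenoxy)triisopropylsilane
Conditions: imidazole, DMF, rt
Reagents that add atoms: triisopropylsilyl chloride (2), CC(C)[Si](Cl)(C(C)C)C(C)C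
Why: Phenol silylation as in step 1 gives the second aryl unit with the same protecting group, so that one fluoride step frees both phenols at the end.

Step 8
Reactants: 12 (5S)-N-methoxy-5-[3-methoxy-4-(triisopropylsilyloxy)phenyl]-N-methyl-2,5-dihydrofuran-3-carboxamide; 14 (4-bromo-2-methoxyphenoxy)triisopropylsilane
Product: 16 [(5S)-5-[3-methoxy-4-(triisopropylsilyloxy)phenyl]-2,5-dihydrofuran-3-yl][3-methoxy-4-(triisopropylsilyloxy)phenyl]methanone, via aryllithium 15 (not isolated)
Conditions: 14, n-BuLi, THF, −78 °C; then 12, −78 °C; AcOH quench at −78 °C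
Reagents that add atoms: (4-bromo-2-methoxyphenoxy)triisopropylsilane (14), COc1cc(Br)ccc1O[Si](C(C)C)(C(C)C)C(C)C
Why: In this Weinreb ketone synthesis, bromine–lithium exchange gives the aryllithium, which should add 1,2 to the amide and stop at the chelated tetrahedral intermediate, so that the enone appears only on work-up; the low temperature favours addition over deprotonation at C5.

Step 9
Reactants: 17 octadecanoyl chloride (stearoyl chloride); 18 paraformaldehyde
Product: 19 chloromethyl octadecanoate
Conditions: ZnCl2 (cat.), neat, 80 °C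
Reagents that add atoms: paraformaldehyde (18), C=O
Why: Lewis-acid-catalysed insertion of formaldehyde into the acyl chloride C–Cl bond is the standard preparation of chloromethyl esters.

Step 10
Reactants: 19 chloromethyl octadecanoate; 20 sodium iodide
Product: 21 iodomethyl octadecanoate
Conditions: NaI, acetone, rt, dark
Reagents that add atoms: sodium iodide (20), [Na+].[I-]
Why: Finkelstein exchange, driven by precipitation of NaCl, should give the iodomethyl ester, whose weak C–I bond makes it a clean source of the stearoyloxymethyl radical.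

Step 11
Reactants: 16 [(5S)-5-[3-methoxy-4-(triisopropylsilyloxy)phenyl]-2,5-dihydrofuran-3-yl][3-methoxy-4-(triisopropylsilyloxy)phenyl]methanone; 21 iodomethyl octadecanoate
Product: 22 [(2S,3R,4R)-4-[3-methoxy-4-(triisopropylsilyloxy)benzoyl]-2-[3-methoxy-4-(triisopropylsilyloxy)phenyl]oxolan-3-yl]methyl octadecanoate
Conditions: 21 (2.5 equiv), (Me3Si)3SiH (1.5 equiv, syringe pump), Et3B (cat.), air, toluene, 0 °C
Reagents that add atoms: iodomethyl octadecanoate (21), CCCCCCCCCCCCCCCCCC(=O)OCI
Why: Iodine abstraction from 21 by (Me3Si)3Si• gives the nucleophilic stearoyloxymethyl radical, which adds to C3, the β-carbon of the ring enone of 16, and the resulting C4 α-keto radical takes hydrogen from the silane and carries the chain. The closest known reaction type is the silane-mediated Giese addition of alkyl iodides to cyclic enones, and acyloxymethyl radicals are known to add to electron-poor alkenes. No ring is closed; the new C3–C9 bond joins the two fragments. C3 is controlled by the C2 aryl group on the neighbouring ring carbon (attack anti to it, 2,3-trans); C4 is controlled by the new C3 arm, which A(1,3) strain with the planar aroyl radical should hold pseudoaxial, so that hydrogen enters anti to it and the kinetic 3,4-cis arrangement results. The step needs addition to outrun reduction of the first radical and needs attack at C3 only: slow addition of the silane and the polarity match (α-oxygenated radical with the enone, electrophilic α-keto radical with Si–H) should secure the former, the polarisation of the enone the latter. The neutral conditions should leave the epimerisable C4 centre, the β-alkoxy ketone, both silyl ethers and the ester untouched.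

Step 12
Reactants: 22 [(2S,3R,4R)-4-[3-methoxy-4-(triisopropylsilyloxy)benzoyl]-2-[3-methoxy-4-(triisopropylsilyloxy)phenyl]oxolan-3-yl]methyl octadecanoate
Product: 23 [(2S,3R,4R)-4-{hydroxy[3-methoxy-4-(triisopropylsilyloxy)phenyl]methyl}-2-[3-methoxy-4-(triisopropylsilyloxy)phenyl]oxolan-3-yl]methyl octadecanoate (both carbinol epimers)
Conditions: NaBH4, CeCl3·7H2O, MeOH/THF, −20 °C
Reagents that add atoms: none
Why: Luche-type borohydride reduction should reduce the aryl ketone chemoselectively beside the ester at low temperature and low basicity, removing the enolisable carbonyl before C4 can epimerise or the β-alkoxy ketone can open; the carbinol configuration is irrelevant because C7' becomes CH2.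

Step 13
Reactants: 23 [(2S,3R,4R)-4-{hydroxy[3-methoxy-4-(triisopropylsilyloxy)phenyl]methyl}-2-[3-methoxy-4-(triisopropylsilyloxy)phenyl]oxolan-3-yl]methyl octadecanoate
Product: 24 [(2S,3R,4R)-2-[3-methoxy-4-(triisopropylsilyloxy)phenyl]-4-{[3-methoxy-4-(triisopropylsilyloxy)phenyl]methyl}oxolan-3-yl]methyl octadecanoate
Conditions: Et3SiH (excess), CF3CO2H, CH2Cl2, −40 → −20 °C
Reagents that add atoms: none
Why: In this ionic hydrogenation the secondary carbinol should ionise to a para-oxygenated benzylic cation that excess silane traps at once, whereas the cyclic benzylic ether at C2 can only open reversibly and should survive the short, cold exposure.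

Step 14
Reactants: 24 [(2S,3R,4R)-2-[3-methoxy-4-(triisopropylsilyloxy)phenyl]-4-{[3-methoxy-4-(triisopropylsilyloxy)phenyl]methyl}oxolan-3-yl]methyl octadecanoate
Product: 25 [(2S,3R,4R)-2-(4-hydroxy-3-methoxyphenyl)-4-[(4-hydroxy-3-methoxyphenyl)methyl]oxolan-3-yl]methyl octadecanoate (target)
Conditions: Bu4NF, AcOH, THF, 0 °C
Reagents that add atoms: none
Why: Fluoride cleavage of aryl silyl ethers is fast because phenoxide is a good leaving group, and the acetic acid buffer should protect the stearate from basic cleavage and the C2 centre from phenoxide-driven ring opening.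

**Compound list**

1 | vanillin | O=Cc1ccc(O)c(OC)c1 | starting material
2 | triisopropylsilyl chloride | CC(C)[Si](Cl)(C(C)C)C(C)C | starting material
3 | 3-methoxy-4-(triisopropylsilyloxy)benzaldehyde | O=Cc1ccc(O[Si](C(C)C)(C(C)C)C(C)C)c(OC)c1 | intermediate
4 | vinylmagnesium bromide | C=C[Mg]Br | starting material
5 | rac-1-[3-methoxy-4-(triisopropylsilyloxy)phenyl]prop-2-en-1-ol | OC(C=C)c1ccc(O[Si](C(C)C)(C(C)C)C(C)C)c(OC)c1 | intermediate
6 | vinyl acetate | CC(=O)OC=C | starting material
7 | (1S)-1-[3-methoxy-4-(triisopropylsilyloxy)phenyl]prop-2-en-1-ol | O[C@@H](C=C)c1ccc(O[Si](C(C)C)(C(C)C)C(C)C)c(OC)c1 | intermediate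
8 | ethyl 2-(bromomethyl)prop-2-enoate | C=C(CBr)C(=O)OCC | starting material
9 | ethyl 2-({[(1S)-1-[3-methoxy-4-(triisopropylsilyloxy)phenyl]prop-2-en-1-yl]oxy}methyl)prop-2-enoate | C=C[C@H](OCC(=C)C(=O)OCC)c1ccc(O[Si](C(C)C)(C(C)C)C(C)C)c(OC)c1 | intermediate
10 | ethyl (5S)-5-[3-methoxy-4-(triisopropylsilyloxy)phenyl]-2,5-dihydrofuran-3-carboxylate | CCOC(=O)C1=C[C@@H](c2ccc(O[Si](C(C)C)(C(C)C)C(C)C)c(OC)c2)OC1 | intermediate
11 | N,O-dimethylhydroxylamine hydrochloride | CNOC.Cl | starting material
12 | (5S)-N-methoxy-5-[3-methoxy-4-(triisopropylsilyloxy)phenyl]-N-methyl-2,5-dihydrofuran-3-carboxamide | CON(C)C(=O)C1=C[C@@H](c2ccc(O[Si](C(C)C)(C(C)C)C(C)C)c(OC)c2)OC1 | intermediate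
13 | 4-bromo-2-methoxyphenol | Oc1ccc(Br)cc1OC | starting material
14 | (4-bromo-2-methoxyphenoxy)triisopropylsilane | COc1cc(Br)ccc1O[Si](C(C)C)(C(C)C)C(C)C | intermediate
15 | [3-methoxy-4-(triisopropylsilyloxy)phenyl]lithium | [Li]c1ccc(O[Si](C(C)C)(C(C)C)C(C)C)c(OC)c1 | intermediate (not isolated)
16 | [(5S)-5-[3-methoxy-4-(triisopropylsilyloxy)phenyl]-2,5-dihydrofuran-3-yl][3-methoxy-4-(triisopropylsilyloxy)phenyl]methanone | O=C(c1ccc(O[Si](C(C)C)(C(C)C)C(C)C)c(OC)c1)C1=C[C@@H](c2ccc(O[Si](C(C)C)(C(C)C)C(C)C)c(OC)c2)OC1 | intermediate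
17 | octadecanoyl chloride | CCCCCCCCCCCCCCCCCC(=O)Cl | starting material
18 | paraformaldehyde (formaldehyde unit) | C=O | starting material
19 | chloromethyl octadecanoate | CCCCCCCCCCCCCCCCCC(=O)OCCl | intermediate
20 | sodium iodide | [Na+].[I-] | starting material
21 | iodomethyl octadecanoate | CCCCCCCCCCCCCCCCCC(=O)OCI | intermediate
22 | [(2S,3R,4R)-4-[3-methoxy-4-(triisopropylsilyloxy)benzoyl]-2-[3-methoxy-4-(triisopropylsilyloxy)phenyl]oxolan-3-yl]methyl octadecanoate | CCCCCCCCCCCCCCCCCC(=O)OC[C@H]1[C@@H](C(=O)c2ccc(O[Si](C(C)C)(C(C)C)C(C)C)c(OC)c2)CO[C@@H]1c1ccc(O[Si](C(C)C)(C(C)C)C(C)C)c(OC)c1 | intermediate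
23 | [(2S,3R,4R)-4-{hydroxy[3-methoxy-4-(triisopropylsilyloxy)phenyl]methyl}-2-[3-methoxy-4-(triisopropylsilyloxy)phenyl]oxolan-3-yl]methyl octadecanoate (carbinol epimers) | CCCCCCCCCCCCCCCCCC(=O)OC[C@H]1[C@@H](C(O)c2ccc(O[Si](C(C)C)(C(C)C)C(C)C)c(OC)c2)CO[C@@H]1c1ccc(O[Si](C(C)C)(C(C)C)C(C)C)c(OC)c1 | intermediate
24 | [(2S,3R,4R)-2-[3-methoxy-4-(triisopropylsilyloxy)phenyl]-4-{[3-methoxy-4-(triisopropylsilyloxy)phenyl]methyl}oxolan-3-yl]methyl octadecanoate | CCCCCCCCCCCCCCCCCC(=O)OC[C@H]1[C@@H](Cc2ccc(O[Si](C(C)C)(C(C)C)C(C)C)c(OC)c2)CO[C@@H]1c1ccc(O[Si](C(C)C)(C(C)C)C(C)C)c(OC)c1 | intermediate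
25 | [(2S,3R,4R)-2-(4-hydroxy-3-methoxyphenyl)-4-[(4-hydroxy-3-methoxyphenyl)methyl]oxolan-3-yl]methyl octadecanoate | CCCCCCCCCCCCCCCCCC(=O)OC[C@H]1[C@@H](Cc2ccc(O)c(OC)c2)CO[C@@H]1c1ccc(O)c(OC)c1 | target

**Step count**

Total steps: 14 (11 in the main line, 3 in two side branches). Longest linear sequence: 11 steps (steps 1–6, 8, 11–14).

**Steps most likely to fail, with fallbacks**

Step 11. Hydrogen transfer to the C4 radical may occur with poor facial selectivity, because the C2 aryl group shields the face that the C3 arm leaves open; the C4 epimer would then form alongside 22. The fallback resets C4 after the coupling in a stereoconvergent way. It sets out from alcohol 23, obtained as a C4-epimer mixture when the unselective material is carried through step 12. Dehydration with Burgess reagent (toluene, 50 °C) should give the exocyclic alkene [(2S,3R)-2-[3-methoxy-4-(triisopropylsilyloxy)phenyl]-4-{[3-methoxy-4-(triisopropylsilyloxy)phenyl]methylidene}oxolan-3-yl]methyl octadecanoate F1, in which C4 is no longer a stereocentre. Heterogeneous hydrogenation (H2, 1 atm, Rh/Al2O3, EtOAc) should then add hydrogen to the face opposite the C3 arm, as in the cis-selective hydrogenation of α-benzylidene-β-substituted lignan lactones, and the route comes back at 24.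

Step 13. Acid-induced ionisation of the benzylic C2–O1 ether may compete with ionisation of the C7' carbinol, leading to reductive ring opening or C2 epimerisation, and the C7' cation may lose a proton towards C4. The fallback replaces the cationic deoxygenation by a radical one (Barton–McCombie). It sets out from 23, which with 1,1'-thiocarbonyldiimidazole and catalytic DMAP (1,2-dichloroethane, 60 °C) should give the thiocarbonyl derivative [(2S,3R,4R)-4-{[(1H-imidazol-1-ylcarbonothioyl)oxy][3-methoxy-4-(triisopropylsilyloxy)phenyl]methyl}-2-[3-methoxy-4-(triisopropylsilyloxy)phenyl]oxolan-3-yl]methyl octadecanoate F2. Bu3SnH with AIBN (toluene, 90 °C) should then reduce it through the benzylic radical, and the route comes back at 24.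

Step 8. The aryllithium may deprotonate the C5–H of the dihydrofuran (benzylic, allylic, next to oxygen and vinylogous to the carbonyl), which would erode the stereocentre or lead to double-bond migration. The fallback forms the ketone under neutral conditions and sets out from ester 10. Hydrolysis with Me3SnOH (1,2-dichloroethane, 70 °C) should give (5S)-5-[3-methoxy-4-(triisopropylsilyloxy)phenyl]-2,5-dihydrofuran-3-carboxylic acid F3. Ghosez reagent (1-chloro-N,N,2-trimethylprop-1-en-1-amine, CH2Cl2, 0 °C) should convert it to (5S)-5-[3-methoxy-4-(triisopropylsilyloxy)phenyl]-2,5-dihydrofuran-3-carbonyl chloride F4. Separately, aryllithium 15 is transmetalated with ZnCl2 to [3-methoxy-4-(triisopropylsilyloxy)phenyl]zinc chloride F5. Negishi acylation of F4 with F5 under Pd(PPh3)4 (zerovalent palladium; THF, rt) should give the ketone, and the route comes back at 16.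

**Further compounds**

F1 | step 11 | [(2S,3R)-2-[3-methoxy-4-(triisopropylsilyloxy)phenyl]-4-{[3-methoxy-4-(triisopropylsilyloxy)phenyl]methylidene}oxolan-3-yl]methyl octadecanoate (E/Z mixture) | CCCCCCCCCCCCCCCCCC(=O)OC[C@H]1C(=Cc2ccc(O[Si](C(C)C)(C(C)C)C(C)C)c(OC)c2)CO[C@@H]1c1ccc(O[Si](C(C)C)(C(C)C)C(C)C)c(OC)c1
F2 | step 13 | [(2S,3R,4R)-4-{[(1H-imidazol-1-ylcarbonothioyl)oxy][3-methoxy-4-(triisopropylsilyloxy)phenyl]methyl}-2-[3-methoxy-4-(triisopropylsilyloxy)phenyl]oxolan-3-yl]methyl octadecanoate | CCCCCCCCCCCCCCCCCC(=O)OC[C@H]1[C@@H](C(OC(=S)n2ccnc2)c2ccc(O[Si](C(C)C)(C(C)C)C(C)C)c(OC)c2)CO[C@@H]1c1ccc(O[Si](C(C)C)(C(C)C)C(C)C)c(OC)c1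
F3 | step 8 | (5S)-5-[3-methoxy-4-(triisopropylsilyloxy)phenyl]-2,5-dihydrofuran-3-carboxylic acid | OC(=O)C1=C[C@@H](c2ccc(O[Si](C(C)C)(C(C)C)C(C)C)c(OC)c2)OC1
F4 | step 8 | (5S)-5-[3-methoxy-4-(triisopropylsilyloxy)phenyl]-2,5-dihydrofuran-3-carbonyl chloride | ClC(=O)C1=C[C@@H](c2ccc(O[Si](C(C)C)(C(C)C)C(C)C)c(OC)c2)OC1
F5 | step 8 | [3-methoxy-4-(triisopropylsilyloxy)phenyl]zinc chloride | Cl[Zn]c1ccc(O[Si](C(C)C)(C(C)C)C(C)C)c(OC)c1
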